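**Retrosynthetic overview**

1. Atom labels used throughout: ring A is the cyclobutane C1(Me)–C2–C3–C4; ring B (six-membered) is C2–C3–C4–C5(=O)–C6–C7(Me); ring C (seven-membered) is C1–C8(OH)–C9–C10(O-angelate)–C11(Me)(CH2OAc)–C3. The strategy rests on this feature: C3 is β to the C5 carbonyl through C4 and carries the quaternary C11, while C6 is α to C5, so a cyclobut-1-ene-1-carboxylate (C4=C3, C5 = ester carbon) can accept a C11 ester dienolate at C3 and then be acylated at C5 by a C6 ester enolate.
2. Late stage: the C10 angelate and the anti C8 hydroxyl come from one Evans–Tishchenko reaction of a β-hydroxy ketone; C9–C10 is an intramolecular aldol bond (ring C); the C8 acetyl and C10 aldehyde come from the CH2OSi arm on C1 and the vinyl group on C11.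
3. Middle: C3–C11 and C5–C6 are formed by a Michael–Dieckmann cascade of cyclobutene 14 with the dienolate of tert-butyl tiglate (ring B). The C7 methyl is added afterwards to the C6=C7 enone of the rigid bicycle, and the tert-butyl ester is reduced early, with C5 protected as its enolate.
4. Early: cyclobutene 14 comes from Wolff ring contraction (ring A) of a 2,2,3-trisubstituted cyclopentanone, made by copper-catalysed asymmetric conjugate addition to 2-methylcyclopent-2-enone with formaldehyde trapping (C2 absolute, C1 relative).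
5. Ring order: A (step 4), then B (step 10), then C (step 21).

Key step: step 10

Remark: "core" means the bicyclo[3.1.1]heptan-2-one C2–C3–C4–C5(=O)–C6–C7 with C1 as the second one-carbon bridge (on C1 the methyl is syn and the C8 arm anti to the C5–C7 bridge; on C3 the C11 arm is anti); centres that are erased in a later step (C4 in 9 and 10, C6 in 19 and 20, C8 in 29) are carried as mixtures and left open in the SMILES.

**Route**

Step 1
Reactants: 1 2-methylcyclopent-2-en-1-one; 2 [2-(1,3-dioxolan-2-yl)ethyl]magnesium bromide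
Product: 4 (2S,3S)-3-[2-(1,3-dioxolan-2-yl)ethyl]-2-(hydroxymethyl)-2-methylcyclopentan-1-one, via bromomagnesium enolate 3 (not isolated)
Conditions: Cu(OTf)2 (5 mol %), chiral hydroxyalkyl imidazolinium salt (NHC precursor, 6 mol %), Et2O, −30 °C; then CH2O (gas, from cracked paraformaldehyde), −30 → 0 °C; H2O/NH4Cl
Reagents that add atoms: formaldehyde, C=O
Why: Copper-catalysed asymmetric conjugate addition of the Grignard reagent sets C2 under ligand control (the ligand enantiomer that gives the 3S ketone is used), and the tetrasubstituted enolate 3 then undergoes an aldol reaction with formaldehyde on the face opposite the new chain, so C1 is formed with its methyl cis and its hydroxymethyl trans to the chain.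

Step 2
Reactants: 4 (2S,3S)-3-[2-(1,3-dioxolan-2-yl)ethyl]-2-(hydroxymethyl)-2-methylcyclopentan-1-one
Product: 5 (2S,3S)-2-{[(tert-butyldiphenylsilyl)oxy]methyl}-3-[2-(1,3-dioxolan-2-yl)ethyl]-2-methylcyclopentan-1-one
Conditions: TBDPSCl, imidazole, DMF, rt
Reagents that add atoms: tert-butyl(chloro)diphenylsilane, CC(C)(C)[Si](Cl)(c1ccccc1)c1ccccc1
Why: Standard silylation of the primary alcohol; the tert-butyldiphenylsilyl ether is chosen because it should survive the later acetal hydrolysis and all base and hydride steps.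

Step 3
Reactants: 5 (2S,3S)-2-{[(tert-butyldiphenylsilyl)oxy]methyl}-3-[2-(1,3-dioxolan-2-yl)ethyl]-2-methylcyclopentan-1-one
Product: 7 (2S,3S)-2-{[(tert-butyldiphenylsilyl)oxy]methyl}-5-diazo-3-[2-(1,3-dioxolan-2-yl)ethyl]-2-methylcyclopentan-1-one, via trifluoroacetyl ketone 6 (not isolated)
Conditions: LiN(SiMe3)2, THF, −78 °C; CF3CO2CH2CF3; then MsN3, Et3N, H2O, MeCN, rt
Reagents that add atoms: methanesulfonyl azide, CS(=O)(=O)N=[N+]=[N-]
Why: Detrifluoroacetylative (Regitz-type) diazo transfer; only C4 can be enolised because C1 is quaternary, so Claisen trifluoroacetylation and azide transfer to 6 place the diazo group regiospecifically.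

Step 4
Reactants: 7 (2S,3S)-2-{[(tert-butyldiphenylsilyl)oxy]methyl}-5-diazo-3-[2-(1,3-dioxolan-2-yl)ethyl]-2-methylcyclopentan-1-one
Product: 9 methyl (2R,3S)-2-{[(tert-butyldiphenylsilyl)oxy]methyl}-3-[2-(1,3-dioxolan-2-yl)ethyl]-2-methylcyclobutane-1-carboxylate (C4 epimers), via cyclobutylidene ketene 8 (not isolated)
Conditions: hν (medium-pressure Hg lamp, Pyrex), MeOH, rt
Reagents that add atoms: methanol, CO
Why: Photochemical Wolff rearrangement; loss of nitrogen and 1,2-shift of the quaternary C1 from C5 to C4 with retention contracts the ring to ketene 8 (ring A), which methanol traps, leaving C1 and C2 untouched.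

Step 5
Reactants: 9 methyl (2R,3S)-2-{[(tert-butyldiphenylsilyl)oxy]methyl}-3-[2-(1,3-dioxolan-2-yl)ethyl]-2-methylcyclobutane-1-carboxylate
Product: 11 methyl (3S,4R)-4-{[(tert-butyldiphenylsilyl)oxy]methyl}-3-[2-(1,3-dioxolan-2-yl)ethyl]-4-methylcyclobut-1-ene-1-carboxylate, via α-phenylselanyl ester 10 (not isolated)
Conditions: LiN(i-Pr)2, THF, −78 °C; PhSeBr; then 30% H2O2, pyridine, CH2Cl2, 0 °C → rt
Reagents that add atoms: none
Why: α-Selenenylation of the ester and selenoxide syn-elimination; C1 has no hydrogen, so the double bond can only form towards C3, and the side chain is still an acetal so no second ester competes for the base.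

Step 6
Reactants: 11 methyl (3S,4R)-4-{[(tert-butyldiphenylsilyl)oxy]methyl}-3-[2-(1,3-dioxolan-2-yl)ethyl]-4-methylcyclobut-1-ene-1-carboxylate
Product: 12 methyl (3S,4R)-4-{[(tert-butyldiphenylsilyl)oxy]methyl}-4-methyl-3-(3-oxopropyl)cyclobut-1-ene-1-carboxylate
Conditions: PPTS, acetone/H2O, 60 °C
Reagents that add atoms: water, O
Why: Acid-catalysed acetal hydrolysis under conditions that the silyl ether and the conjugated ester should tolerate.

Step 7
Reactants: 12 methyl (3S,4R)-4-{[(tert-butyldiphenylsilyl)oxy]methyl}-4-methyl-3-(3-oxopropyl)cyclobut-1-ene-1-carboxylate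
Product: 13 methyl (3S,4R)-3-(2-carboxyethyl)-4-{[(tert-butyldiphenylsilyl)oxy]methyl}-4-methylcyclobut-1-ene-1-carboxylate
Conditions: NaClO2, NaH2PO4, 2-methylbut-2-ene, t-BuOH/H2O, 0 °C → rt
Reagents that add atoms: sodium chlorite, [Na+].[O-]Cl=O
Why: Pinnick oxidation of the aldehyde, which does not touch the electron-poor cyclobutene.

Step 8
Reactants: 13 methyl (3S,4R)-3-(2-carboxyethyl)-4-{[(tert-butyldiphenylsilyl)oxy]methyl}-4-methylcyclobut-1-ene-1-carboxylate
Product: 14 methyl (3S,4R)-4-{[(tert-butyldiphenylsilyl)oxy]methyl}-3-(3-methoxy-3-oxopropyl)-4-methylcyclobut-1-ene-1-carboxylate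
Conditions: MeI, K2CO3, DMF, rt
Reagents that add atoms: iodomethane, CI
Why: O-Alkylation of the carboxylate under mild carbonate conditions that should not add to the strained enoate.

Step 9
Reactants: 15 tiglic acid
Product: 16 tert-butyl (E)-2-methylbut-2-enoate
Conditions: isobutene, H2SO4 (cat.), CH2Cl2, sealed vessel, rt
Reagents that add atoms: 2-methylpropene, CC(C)=C
Why: Acid-catalysed addition of the carboxylic acid to isobutene gives the tert-butyl ester with the E double bond unchanged.

Step 10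
Reactants: 14 methyl (3S,4R)-4-{[(tert-butyldiphenylsilyl)oxy]methyl}-3-(3-methoxy-3-oxopropyl)-4-methylcyclobut-1-ene-1-carboxylate; 16 tert-butyl (E)-2-methylbut-2-enoate
Product: 19 core β-keto ester with C6 CO2Me; C7 H2; C8 = CH2OTBDPS; C11 = C(Me)(CH=CH2)(CO2t-Bu), via lithium dienolate 17 (not isolated), via cyclobutane ester enolate 18 (not isolated)
Conditions: 16 (1.3 equiv), LiN(i-Pr)2 (1.25 equiv), THF/DMPU (5:1), −78 °C; add 14, −78 °C; then KOt-Bu, t-BuOH, −78 → 0 °C; AcOH
Reagents that add atoms: none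
Why: Proposed new method: the dienolate 17 adds through its fully substituted α-carbon (C11) to C3 of the strained enoate 14 to give the C4 ester enolate 18; tert-butoxide/tert-butanol then moves the proton from C6 to C4, and the C6 enolate acylates the C4 ester carbon C5 in a 6-(enolexo)-exo-trig Dieckmann closure of ring B, driven by deprotonation of the β-keto ester. The closest known reactions are conjugate additions of ester enolates to cyclobut-1-enecarboxylates and Michael-initiated Dieckmann annulations; their combination on a 3,4,4-trisubstituted cyclobutene has no precedent. C3 is set by attack anti to the adjacent C2 chain; C4 is set by equilibration, which puts its ester trans to the bulky C11 group and cis to the C2 chain, the only epimer able to cyclise. C11 is set in the C–C bond formation: with DMPU-solvated lithium an open antiperiplanar transition state is expected, with the enolate carbon anti to C4, the methyl under the ring between C2 and C4 and the vinyl group between C4 and the C3 hydrogen, which is the required configuration, whereas a lithium-bridged closed arrangement would give the C11 epimer. The step also needs α- rather than γ-attack of the dienolate (kinetic conditions at −78 °C) and discrimination between three esters: the tert-butyl ester is too hindered to be an acceptor, and direct closure of 18 onto the side-chain ester gives a bridgehead β-keto ester that cannot be deprotonated between its carbonyls and should revert under the alkoxide, so only 19 accumulates as its enolate.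

Step 11
Reactants: 19 core β-keto ester with C6 CO2Me; C7 H2; C8 = CH2OTBDPS; C11 = C(Me)(CH=CH2)(CO2t-Bu)
Product: 21 C6=C7 enone ester of the core (C8 = CH2OTBDPS; C11 = C(Me)(CH=CH2)(CO2t-Bu)), via C6 phenylselanyl β-keto ester 20 (not isolated)
Conditions: NaH, THF, 0 °C; PhSeCl, −78 °C; then 30% H2O2, pyridine, CH2Cl2, 0 °C
Reagents that add atoms: none
Why: Selenenylation of the β-keto ester at C6 and selenoxide syn-elimination towards the C7 hydrogens; the preformed enolate reacts far faster than the hindered vinyl group and the bridgehead C4 cannot take part.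

Step 12
Reactants: 21 C6=C7 enone ester of the core
Product: 22 core β-keto ester with C7 methyl (C6 CO2Me trans to it; C8 = CH2OTBDPS; C11 = C(Me)(CH=CH2)(CO2t-Bu))
Conditions: MeMgBr, CuBr·SMe2 (10 mol %), THF, −40 °C; H2O/NH4Cl
Reagents that add atoms: methylmagnesium bromide, C[Mg]Br
Why: Copper-catalysed conjugate addition to the doubly activated enone; the methyl enters C7 from the side of the C3 bridge, whose inward substituent is hydrogen, because the C1 bridge holds its methyl over the enone (the facial rule of verbenone-type bicyclo[3.1.1]heptenones), which sets C7 as in the target.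

Step 13
Reactants: 22 core β-keto ester with C7 methyl
Product: 23 core ketone with C6 H2; C7 methyl; C8 = CH2OTBDPS; C11 = C(Me)(CH=CH2)(CO2t-Bu)
Conditions: LiCl, H2O, DMSO, 130 °C
Reagents that add atoms: none
Why: Krapcho dealkoxycarbonylation; chloride demethylates the methyl ester and the β-keto carboxylate loses carbon dioxide, while the tert-butyl ester is inert to SN2 cleavage.

Step 14
Reactants: 23 core ketone with C6 H2; C7 methyl; C8 = CH2OTBDPS; C11 = C(Me)(CH=CH2)(CO2t-Bu)
Product: 25 core ketone with C11 = C(Me)(CH=CH2)(CH2OH); C8 = CH2OTBDPS, via lithium C5–C6 enolate 24 (not isolated)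
Conditions: LiN(i-Pr)2 (1.2 equiv), THF, −78 °C; then LiAlH4, −78 °C → rt; aq. KNaC4H4O6
Reagents that add atoms: none
Why: The ketone is masked in the flask as its lithium enolate 24 (the bridgehead C4 cannot enolise), which LiAlH4 does not reduce, so only the hindered tert-butyl ester is reduced and the ketone returns on work-up.

Step 15
Reactants: 25 core ketone with C11 = C(Me)(CH=CH2)(CH2OH); C8 = CH2OTBDPS
Product: 26 core ketone with C11 = C(Me)(CH=CH2)(CH2OAc); C8 = CH2OTBDPS
Conditions: Ac2O, pyridine, DMAP (cat.), CH2Cl2, rt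
Reagents that add atoms: acetic anhydride, CC(=O)OC(C)=O
Why: Acetylation of the only free hydroxyl installs the acetate of the target.

Step 16
Reactants: 26 core ketone with C11 = C(Me)(CH=CH2)(CH2OAc); C8 = CH2OTBDPS
Product: 27 core ketone with C8 = CH2OH; C11 = C(Me)(CH=CH2)(CH2OAc)
Conditions: Bu4NF, AcOH, THF, rt
Reagents that add atoms: none
Why: Fluoride cleaves the silyl ether; buffering with acetic acid should prevent acetate hydrolysis or migration.

Step 17
Reactants: 27 core ketone with C8 = CH2OH; C11 = C(Me)(CH=CH2)(CH2OAc)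
Product: 28 core ketone with C8 = CHO; C11 = C(Me)(CH=CH2)(CH2OAc)
Conditions: Dess–Martin periodinane, NaHCO3, CH2Cl2, rt
Reagents that add atoms: none
Why: Dess–Martin oxidation of the neopentyl primary alcohol to an aldehyde that cannot enolise.

Step 18
Reactants: 28 core ketone with C8 = CHO; C11 = C(Me)(CH=CH2)(CH2OAc)
Product: 29 core ketone with C8 = CH(OH)CH3 (C8 epimers); C11 = C(Me)(CH=CH2)(CH2OAc)
Conditions: MeTi(Oi-Pr)3, THF, −40 → 0 °C
Reagents that add atoms: methyltitanium triisopropoxide, C[Ti](OC(C)C)(OC(C)C)OC(C)C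
Why: Chemoselective carbonyl methylation; the titanium reagent adds to aldehydes far faster than to ketones and leaves esters alone, so only C8 is methylated.

Step 19
Reactants: 29 core ketone with C8 = CH(OH)CH3; C11 = C(Me)(CH=CH2)(CH2OAc)
Product: 30 core ketone with C8 = C(=O)CH3; C11 = C(Me)(CH=CH2)(CH2OAc)
Conditions: Dess–Martin periodinane, NaHCO3, CH2Cl2, rt
Reagents that add atoms: none
Why: Dess–Martin oxidation of the secondary alcohol gives the C8 methyl ketone and removes the C8 mixture.

Step 20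
Reactants: 30 core ketone with C8 = C(=O)CH3; C11 = C(Me)(CH=CH2)(CH2OAc)
Product: 31 core ketone with C8 = C(=O)CH3; C11 = C(Me)(CHO)(CH2OAc)
Conditions: O3, CH2Cl2, −78 °C; PPh3
Reagents that add atoms: ozone, [O-][O+]=O
Why: Ozonolysis of the only alkene with reductive work-up unmasks the C10 aldehyde, which has no α-hydrogen.

Step 21
Reactants: 31 core ketone with C8 = C(=O)CH3; C11 = C(Me)(CHO)(CH2OAc)
Product: 32 tricyclic β-hydroxy ketone (C10 OH; C8 ketone; C5 ketone; C11 CH2OAc)
Conditions: LiN(SiMe3)2 (2.2 equiv), THF, −78 °C; AcOH, −78 °C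
Reagents that add atoms: none
Why: Intramolecular aldol addition (7-(enolexo)-exo-trig closure of ring C); the deprotonated C9 methyl attacks the C10 aldehyde, the deprotonated C6 position has no electrophile in reach, and the lithium-bound aldehyde oxygen is expected to turn to the side of the smaller C11 substituent (methyl rather than acetoxymethyl), giving the C10 hydroxyl cis to that methyl.

Step 22
Reactants: 33 angelic acid
Product: 34 (Z)-2-methylbut-2-en-1-ol
Conditions: LiAlH4, Et2O, 0 °C
Reagents that add atoms: none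
Why: Hydride reduction of the acid at low temperature should leave the trisubstituted Z alkene in place.

Step 23
Reactants: 34 (Z)-2-methylbut-2-en-1-ol
Product: 35 (Z)-2-methylbut-2-enal
Conditions: MnO2, CH2Cl2, 0 °C, dark; used at once as a solution
Reagents that add atoms: none
Why: Allylic oxidation with manganese dioxide under neutral conditions, which should keep the Z geometry if the aldehyde is used immediately.

Step 24
Reactants: 32 tricyclic β-hydroxy ketone; 35 (Z)-2-methylbut-2-enal
Product: 36 CNP0212099.1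
Conditions: 35 (6 equiv), SmI2 (0.3 equiv), THF, −10 °C, dark
Reagents that add atoms: none
Why: Evans–Tishchenko reaction; the aldehyde adds to the C10 hydroxyl and passes its formyl hydrogen intramolecularly to the C8 ketone through a six-membered transition state, which gives the C8 alcohol anti to C10 and leaves the oxidised aldehyde as the C10 angelate, while the C5 ketone has no β-hydroxyl and should not be reduced.

**Compound list**

1 | 2-methylcyclopent-2-en-1-one | CC1=CCCC1=O | starting material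
2 | [2-(1,3-dioxolan-2-yl)ethyl]magnesium bromide | Br[Mg]CCC1OCCO1 | starting material
3 | bromomagnesium 3-[2-(1,3-dioxolan-2-yl)ethyl]-2-methylcyclopent-1-en-1-olate (not isolated) | CC1=C(O[Mg]Br)CC[C@@H]1CCC1OCCO1 | intermediate
4 | (2S,3S)-3-[2-(1,3-dioxolan-2-yl)ethyl]-2-(hydroxymethyl)-2-methylcyclopentan-1-one | O=C1CC[C@H](CCC2OCCO2)[C@@]1(C)CO | intermediate
5 | (2S,3S)-2-{[(tert-butyldiphenylsilyl)oxy]methyl}-3-[2-(1,3-dioxolan-2-yl)ethyl]-2-methylcyclopentan-1-one | O=C1CC[C@H](CCC2OCCO2)[C@@]1(C)CO[Si](c1ccccc1)(c1ccccc1)C(C)(C)C | intermediate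
6 | 5-(trifluoroacetyl) derivative of 5 (not isolated) | O=C1C(C(=O)C(F)(F)F)C[C@H](CCC2OCCO2)[C@@]1(C)CO[Si](c1ccccc1)(c1ccccc1)C(C)(C)C | intermediate
7 | (2S,3S)-2-{[(tert-butyldiphenylsilyl)oxy]methyl}-5-diazo-3-[2-(1,3-dioxolan-2-yl)ethyl]-2-methylcyclopentan-1-one | O=C1C(=[N+]=[N-])C[C@H](CCC2OCCO2)[C@@]1(C)CO[Si](c1ccccc1)(c1ccccc1)C(C)(C)C | intermediate
8 | cyclobutylidene ketene from ring contraction of 7 (not isolated) | O=C=C1C[C@H](CCC2OCCO2)[C@@]1(C)CO[Si](c1ccccc1)(c1ccccc1)C(C)(C)C | intermediate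
9 | methyl (2R,3S)-2-{[(tert-butyldiphenylsilyl)oxy]methyl}-3-[2-(1,3-dioxolan-2-yl)ethyl]-2-methylcyclobutane-1-carboxylate (C4 epimers) | COC(=O)C1C[C@H](CCC2OCCO2)[C@@]1(C)CO[Si](c1ccccc1)(c1ccccc1)C(C)(C)C | intermediate
10 | 1-(phenylselanyl) derivative of 9 (not isolated) | COC(=O)C1([Se]c2ccccc2)C[C@H](CCC2OCCO2)[C@@]1(C)CO[Si](c1ccccc1)(c1ccccc1)C(C)(C)C | intermediate
11 | methyl (3S,4R)-4-{[(tert-butyldiphenylsilyl)oxy]methyl}-3-[2-(1,3-dioxolan-2-yl)ethyl]-4-methylcyclobut-1-ene-1-carboxylate | COC(=O)C1=C[C@H](CCC2OCCO2)[C@@]1(C)CO[Si](c1ccccc1)(c1ccccc1)C(C)(C)C | intermediate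
12 | methyl (3S,4R)-4-{[(tert-butyldiphenylsilyl)oxy]methyl}-4-methyl-3-(3-oxopropyl)cyclobut-1-ene-1-carboxylate | COC(=O)C1=C[C@H](CCC=O)[C@@]1(C)CO[Si](c1ccccc1)(c1ccccc1)C(C)(C)C | intermediate
13 | methyl (3S,4R)-3-(2-carboxyethyl)-4-{[(tert-butyldiphenylsilyl)oxy]methyl}-4-methylcyclobut-1-ene-1-carboxylate | COC(=O)C1=C[C@H](CCC(=O)O)[C@@]1(C)CO[Si](c1ccccc1)(c1ccccc1)C(C)(C)C | intermediate
14 | methyl (3S,4R)-4-{[(tert-butyldiphenylsilyl)oxy]methyl}-3-(3-methoxy-3-oxopropyl)-4-methylcyclobut-1-ene-1-carboxylate (key-step precursor) | COC(=O)C1=C[C@H](CCC(=O)OC)[C@@]1(C)CO[Si](c1ccccc1)(c1ccccc1)C(C)(C)C | intermediate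
15 | tiglic acid, (E)-2-methylbut-2-enoic acid | C/C=C(\C)C(=O)O | starting material
16 | tert-butyl (E)-2-methylbut-2-enoate | C/C=C(\C)C(=O)OC(C)(C)C | intermediate
17 | lithium 1-tert-butoxy-2-methylbuta-1,3-dien-1-olate (not isolated) | C=CC(C)=C(O[Li])OC(C)(C)C | intermediate
18 | lithium C4 ester enolate of the Michael adduct of 17 and 14 (not isolated) | COC(O[Li])=C1[C@@H]([C@@](C)(C(=O)OC(C)(C)C)C=C)[C@H](CCC(=O)OC)[C@@]1(C)CO[Si](c1ccccc1)(c1ccccc1)C(C)(C)C | intermediate
19 | core β-keto ester: C6 CO2Me (epimers/enol), C7 H2, C8 = CH2OTBDPS, C11 = C(Me)(CH=CH2)(CO2t-Bu) (key-step product) | C[C@@]1(CO[Si](c3ccccc3)(c3ccccc3)C(C)(C)C)[C@@H]2[C@H]([C@@](C)(C(=O)OC(C)(C)C)C=C)[C@H]1C(=O)C(C(=O)OC)C2 | intermediate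
20 | C6 phenylselanyl derivative of 19 (not isolated) | C[C@@]1(CO[Si](c3ccccc3)(c3ccccc3)C(C)(C)C)[C@@H]2[C@H]([C@@](C)(C(=O)OC(C)(C)C)C=C)[C@H]1C(=O)C([Se]c3ccccc3)(C(=O)OC)C2 | intermediate
21 | C6=C7 enone ester of the core (3-methoxycarbonylbicyclo[3.1.1]hept-3-en-2-one) | C[C@@]1(CO[Si](c3ccccc3)(c3ccccc3)C(C)(C)C)[C@@H]2[C@H]([C@@](C)(C(=O)OC(C)(C)C)C=C)[C@H]1C(=O)C(C(=O)OC)=C2 | intermediate
22 | core β-keto ester with C7 methyl, drawn as the C6 epimer with the ester trans to that methyl | C[C@@]1(CO[Si](c3ccccc3)(c3ccccc3)C(C)(C)C)[C@@H]2[C@H]([C@@](C)(C(=O)OC(C)(C)C)C=C)[C@H]1C(=O)[C@H](C(=O)OC)[C@H]2C | intermediate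
23 | core ketone: C6 H2, C7 methyl, C8 = CH2OTBDPS, C11 = C(Me)(CH=CH2)(CO2t-Bu) | C[C@@]1(CO[Si](c3ccccc3)(c3ccccc3)C(C)(C)C)[C@@H]2[C@H]([C@@](C)(C(=O)OC(C)(C)C)C=C)[C@H]1C(=O)C[C@H]2C | intermediate
24 | lithium C5–C6 enolate of 23 (not isolated) | C[C@@]1(CO[Si](c3ccccc3)(c3ccccc3)C(C)(C)C)[C@@H]2[C@H]([C@@](C)(C(=O)OC(C)(C)C)C=C)[C@H]1C(O[Li])=C[C@H]2C | intermediate
25 | core ketone: C11 = C(Me)(CH=CH2)(CH2OH), C8 = CH2OTBDPS | C[C@@]1(CO[Si](c3ccccc3)(c3ccccc3)C(C)(C)C)[C@@H]2[C@H]([C@@](C)(CO)C=C)[C@H]1C(=O)C[C@H]2C | intermediate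
26 | core ketone: C11 = C(Me)(CH=CH2)(CH2OAc), C8 = CH2OTBDPS | C[C@@]1(CO[Si](c3ccccc3)(c3ccccc3)C(C)(C)C)[C@@H]2[C@H]([C@@](C)(COC(C)=O)C=C)[C@H]1C(=O)C[C@H]2C | intermediate
27 | core ketone: C8 = CH2OH, C11 = C(Me)(CH=CH2)(CH2OAc) | C[C@@]1(CO)[C@@H]2[C@H]([C@@](C)(COC(C)=O)C=C)[C@H]1C(=O)C[C@H]2C | intermediate
28 | core ketone: C8 = CHO, C11 = C(Me)(CH=CH2)(CH2OAc) | C[C@@]1(C=O)[C@@H]2[C@H]([C@@](C)(COC(C)=O)C=C)[C@H]1C(=O)C[C@H]2C | intermediate
29 | core ketone: C8 = CH(OH)CH3 (C8 epimers), C11 = C(Me)(CH=CH2)(CH2OAc) | C[C@@]1(C(C)O)[C@@H]2[C@H]([C@@](C)(COC(C)=O)C=C)[C@H]1C(=O)C[C@H]2C | intermediate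
30 | core ketone: C8 = C(=O)CH3, C11 = C(Me)(CH=CH2)(CH2OAc) | C[C@@]1(C(C)=O)[C@@H]2[C@H]([C@@](C)(COC(C)=O)C=C)[C@H]1C(=O)C[C@H]2C | intermediate
31 | core ketone: C8 = C(=O)CH3, C11 = C(Me)(CHO)(CH2OAc) | C[C@@]1(C(C)=O)[C@@H]2[C@H]([C@@](C)(COC(C)=O)C=O)[C@H]1C(=O)C[C@H]2C | intermediate
32 | tricyclic β-hydroxy ketone: C10 OH (cis to the C11 methyl), C8 ketone, C5 ketone, C11 CH2OAc | O[C@@H]1CC(=O)[C@]2(C)[C@@H]3[C@@H]([C@H]2C(=O)C[C@H]3C)[C@@]1(C)COC(C)=O | intermediate
33 | angelic acid, (Z)-2-methylbut-2-enoic acid | C/C=C(/C)C(=O)O | starting material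
34 | (Z)-2-methylbut-2-en-1-ol | C/C=C(/C)CO | intermediate
35 | (Z)-2-methylbut-2-enal | C/C=C(/C)C=O | intermediate
36 | CNP0212099.1 | C/C=C(/C)C(=O)O[C@@H]1C[C@@H](O)[C@]2(C)[C@@H]3[C@@H]([C@H]2C(=O)C[C@H]3C)[C@@]1(C)COC(C)=O | target

**Step count and risks**

Total step count: 24. Longest linear sequence: 21 steps (steps 1–8, 10–21 and 24).

Steps most likely to fail:

1. Step 10. The fully substituted dienolate carbon may fail to reach the hindered C3 (no addition, or attack through the γ-carbon). A lithium-bridged transition state may erode or invert the C11 configuration. The Dieckmann closure to the strained bicycle may stall. Fallback, setting out from 14 and coming back at 19, with known reactions only: conjugate addition of the small lithium enolate of tert-butyl propanoate to 14 (THF, −78 °C, AcOH quench) would give the propanoate Michael adduct F1. A separate Dieckmann condensation (KOt-Bu, THF, 0 °C) would close ring B to the C11-H β-keto ester F2. Double deprotonation (LiN(i-Pr)2, 2.2 equiv) and conjugate addition of the C11 ester enolate to phenyl vinyl sulfoxide would give the sulfoxide F3, at which stage the C11 epimers would be separated. Sulfoxide thermolysis (toluene, 110 °C) would unveil the vinyl group of 19.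

2. Step 21. The ring-closing aldol may show poor facial selectivity at the aldehyde (C10 epimer), revert by retro-aldol on warming, or dehydrate. Fallback, setting out from 31 and coming back at 32: aldol condensation under amine–acid catalysis (pyrrolidine, AcOH, toluene, 60 °C) would give the cycloheptenone F4 and erase the C10 centre. Copper-catalysed enantioselective conjugate borylation (CuCl, NaOt-Bu, chiral bisphosphine, B2pin2, MeOH, THF) would give the β-boryl ketone F5 with C10 set by the ligand. Oxidation with retention (NaBO3, THF/H2O) would return 32.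

3. Step 24. The Z enal or the product ester may isomerise to the E (tiglate) series under the samarium conditions, and hydride transfer from a conjugated aldehyde at a hindered hydroxyl may be slow. Fallback, setting out from 32 and coming back at 36: hydroxyl-directed anti reduction of the C8 ketone (Me4NBH(OAc)3, MeCN/AcOH, −30 °C) would give the anti diol F6. Silylation of the less hindered C8 hydroxyl, whose neighbour C1 is tied back in the cyclobutane (Et3SiCl, imidazole, CH2Cl2, −20 °C), would give the C8 triethylsilyl ether F7. Yamaguchi esterification with angelic acid 33 (2,4,6-trichlorobenzoyl chloride, Et3N; then F7, toluene, 75 °C) would give the silylated angelate F8. Desilylation (HF·pyridine, THF, 0 °C) would give 36.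

**Further compounds**

F1 | step 10 | propanoate Michael adduct: cyclobutane with C4 CO2Me, C3 CH(Me)CO2t-Bu (C11 epimers), C2 CH2CH2CO2Me, C1 Me and CH2OTBDPS | COC(=O)[C@@H]1[C@@H](C(C)C(=O)OC(C)(C)C)[C@H](CCC(=O)OC)[C@@]1(C)CO[Si](c1ccccc1)(c1ccccc1)C(C)(C)C
F2 | step 10 | C11-H β-keto ester: core with C6 CO2Me, C7 H2, C8 = CH2OTBDPS, C11 = CH(Me)(CO2t-Bu) | C[C@@]1(CO[Si](c3ccccc3)(c3ccccc3)C(C)(C)C)[C@@H]2[C@H](C(C)C(=O)OC(C)(C)C)[C@H]1C(=O)C(C(=O)OC)C2
F3 | step 10 | sulfoxide: as 19 with CH2CH2S(O)Ph in place of vinyl on C11 | C[C@@]1(CO[Si](c3ccccc3)(c3ccccc3)C(C)(C)C)[C@@H]2[C@H]([C@@](C)(C(=O)OC(C)(C)C)CCS(=O)c3ccccc3)[C@H]1C(=O)C(C(=O)OC)C2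
F4 | step 21 | cycloheptenone: tricycle with C8 ketone and C9=C10 double bond | C1=CC(=O)[C@]2(C)[C@@H]3[C@@H]([C@H]2C(=O)C[C@H]3C)[C@@]1(C)COC(C)=O
F5 | step 21 | β-boryl ketone: tricycle with pinacolboryl on C10 and C8 ketone | CC1(C)OB(OC1(C)C)[C@@H]1CC(=O)[C@]2(C)[C@@H]3[C@@H]([C@H]2C(=O)C[C@H]3C)[C@@]1(C)COC(C)=O
F6 | step 24 | anti diol: tricycle with C8 OH and C10 OH | O[C@@H]1C[C@@H](O)[C@]2(C)[C@@H]3[C@@H]([C@H]2C(=O)C[C@H]3C)[C@@]1(C)COC(C)=O
F7 | step 24 | C8 triethylsilyl ether of the anti diol | O[C@@H]1C[C@@H](O[Si](CC)(CC)CC)[C@]2(C)[C@@H]3[C@@H]([C@H]2C(=O)C[C@H]3C)[C@@]1(C)COC(C)=O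
F8 | step 24 | C8 triethylsilyl ether of the target | C/C=C(/C)C(=O)O[C@@H]1C[C@@H](O[Si](CC)(CC)CC)[C@]2(C)[C@@H]3[C@@H]([C@H]2C(=O)C[C@H]3C)[C@@]1(C)COC(C)=O
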